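## Structural features

The target is methyl 3-[(2S,3R)-2-(4-hydroxy-3,5-dimethoxyphenyl)-3-(hydroxymethyl)-7-methoxy-2,3-dihydrobenzofuran-5-yl]propanoate. Ring A (the benzo ring) is fused through C3a and C7a to a dihydrofuran ring; it carries a methoxy group at C7 and the methyl propanoate chain at C5, and a syringyl ring sits on C2. C2 (S) and C3 (R) are adjacent stereocentres, with the aryl group and the hydroxymethyl group trans. The fragile parts are the free, electron-rich syringyl phenol (oxidant-sensitive), the benzylic C2–O1 bond para to it (open to acid ionisation and hydrogenolysis), the methyl ester (no hydride or organolithium after it is made) and the primary alcohol. The real difficulty is to make ring A with oxygen on the adjacent carbons C7a and C7 and a carbon chain at C5 without regiochemical doubt, while the trans C2/C3 pair is set in absolute terms. The key step exploits the fact that the C7 oxygen is ortho to C7a. If C7a and C7 are the two carbons of an alkynyl ether on the C2 oxygen, and C3a, C4, C5 and C6 are the carbons of a 2,4-disubstituted furan attached to C3, a gold furan–yne rearrangement forms C3a–C7a and C6–C7 and moves the furan oxygen onto C7. Both stereocentres then lie in the three-atom tether (C3, C2, O1) and can be set beforehand by one auxiliary-controlled syn aldol reaction.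

## Logic of the disconnections

**31 to 30.** The two exocyclic O–CH2Ph bonds (syringyl oxygen and the C3 hydroxymethyl oxygen) are cut. Both free O–H groups thus appear only in the last step, under neutral reduction, and no intermediate after 18 carries an O–H that could add to an activated alkyne or be oxidised. The forward step must cleave these two ethers and spare the endocyclic benzylic C2–O1 bond.

**30 to 29, 27 and 26.** The ester O–CH3 bond, then the oxidation level of the chain terminus, then its O–Si bond are cut. A methyl ester cannot pass the organolithium and hydride steps, so the chain travels as a silyl ether and is an inert spectator until after the key step. The oxidation must tolerate two electron-rich arenes, so it is placed after every phenol is capped.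

**26 to 25.** The C7 O–CH3 bond is cut. The key step delivers this oxygen as the only free phenol in the molecule, so the methylation needs no selectivity.

**25 to 22 (key).** C3a–C7a, C6–C7 and the C7–O bond are cut; ring A falls back to a furan plus a terminal alkynyl ether. Two rings are removed at once and the arene substitution problem is reduced to a 2,4-disubstituted furan. Structures 22 and 25 were checked against the mechanism and are kept as drawn: the tether carbon sits on furan C2 (future C3a), the chain on furan C4 (future C5), furan C5 is unsubstituted (future C6–H), the alkyne is terminal (C7 must carry hydrogen to become a phenol), and the descriptors (1S,2R) in 22 and (2S,3R) in 25 describe the same spatial arrangement. The forward step demands attack at the oxygen-bearing alkyne carbon, the furan as the only effective nucleophile, and the absence of water and acid.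

**22 to 18 and 19.** The O–C(sp) bond is cut. The alcohol oxygen of 18 becomes O1 and 19 supplies C7a and C7. The carbinol C–O bond must stay intact so that C2 keeps its configuration, and the other groups must survive KH and n-BuLi, which is why every oxygen is an ether.

**18 to 17 and 16.** The primary O–CH2Ph bond and then the oxidation level of the hydroxymethyl carbon (the acyl–N bond) are cut. This leads to the aldol adduct and releases the auxiliary. The forward benzylation must distinguish the primary from the secondary benzylic hydroxyl.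

**16 to 12 and 14.** The future C2–C3 bond is cut. This is the only stereo-defining disconnection: a syn aldol sets both centres with a known sense, and syn in the open chain becomes trans in the ring because the oxygen and the furan carbon both end up in the ring.

**14 to 13.** The O–CH2Ph bond of the aldehyde component is cut.

**12 to 9 and 10.** The N–acyl bond is cut.

**9 to 6, then to 4 and 5.** The bond between the furfuryl carbon and the carboxyl carbon is cut. This is a one-carbon homologation of an aldehyde, chosen because furfuryl halides do not give clean cyanide displacement. The forward step must use hydride at the furfuryl position and must not lose the silyl ether.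

**4 to 1 and 2.** The furan C4–CH2 bond is cut by sp2–sp3 cross-coupling. The bromine in 1 fixes the 2,4-pattern of the furan from a commercial compound.

## Other disconnections considered

**Alternative 1: flavanone ring contraction.**
- Cut: the C3–C3a bond of the ester A1, methyl (2S,3S)-5-bromo-2-(3,5-dimethoxy-4-pivaloyloxyphenyl)-7-methoxy-2,3-dihydrobenzofuran-3-carboxylate. Its precursor is the flavanone A2, (2S)-6-bromo-2-(3,5-dimethoxy-4-pivaloyloxyphenyl)-8-methoxychroman-4-one.
- Forward step: PhI(OAc)2 (trivalent iodine) with H2SO4 in HC(OMe)3 would convert A2 through its enol ether into an alpha-iodane. Ring A would then shift from the ketal carbon to the alpha-carbon with loss of iodobenzene, contracting the pyranone and leaving the old carbonyl carbon as the methyl ester.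
- In favour: ring A is bought as an arene, so its substitution is not at issue. The 1,2-shift is expected to give the trans ester. Only one stereocentre has to be made beforehand. The reaction type is established for flavanones.
- Against: an enantioenriched 2-arylchromanone can open and reclose by retro-oxa-Michael reaction, and the step runs in strong acid, so the C2 configuration is at risk. The oxygenated ring on C2 can migrate instead of ring A and give an isoflavone; the pivalate is there to damp this but two methoxy groups remain. Ester reduction, pivalate removal and conversion of the bromide into the propanoate chain still follow.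
- Comparison: on precedent for the key step and on step count this alternative is the better plan. On structure it closes one ring where the chosen plan closes two, and on stereocontrol it is weaker, because the chosen plan sets both centres under auxiliary control with no acid-labile stereocentre.

**Alternative 2: formal 4+1 annulation.**
- Cut: C2–C3 and O1–C2 of the dihydrobenzofuran A3, methyl 3-[(2S,3R)-2-(4-benzyloxy-3,5-dimethoxyphenyl)-3-(tert-butyldimethylsilyloxymethyl)-7-methoxy-2,3-dihydrobenzofuran-5-yl]propanoate. The partners are the sulfone A4, methyl 3-{4-hydroxy-3-methoxy-5-[2-(tert-butyldimethylsilyloxy)-1-(4-methylphenylsulfonyl)ethyl]phenyl}propanoate, and a chiral benzylsulfonium salt such as A5, 1-(4-benzyloxy-3,5-dimethoxybenzyl)-trans-2,5-dimethylthiolan-1-ium triflate.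
- Forward step: Cs2CO3 would eliminate sulfinate from A4 to give the ortho-quinone methide and deprotonate A5. The ylide carbon would add to the methide carbon (future C3), and the phenoxide would then displace the sulfide at C2 in a 5-exo-tet closure.
- In favour: it is the most convergent plan. The propanoate is carried as the methyl ester itself, which the chosen plan cannot do. A3 would be two deprotections from the target.
- Against: both stereocentres are made in one intermolecular step, with the absolute sense resting on a stoichiometric chiral sulfide; which enantiomer of the sulfide is needed would have to be found. The quinone methide carries an alkyl substituent with hydrogens next to the methide carbon and can tautomerise to a vinylphenol. Semi-stabilised ylides bearing electron-rich aryl groups are expected to give modest control.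
- Comparison: on step economy and functional-group economy it is the better plan. On mechanism it is a known class, but not for this substitution pattern in asymmetric form. On security of the absolute and relative configuration the chosen plan is stronger.

**Alternative 3: para-quinone methide cyclisation.**
- Cut: O1–C2 of the bromide A6, 4-[(2S,3R)-5-bromo-3-(hydroxymethyl)-7-methoxy-2,3-dihydrobenzofuran-2-yl]-2,6-dimethoxyphenol. The precursor is the diarylpropanol A7, (2R)-2-(5-bromo-2-hydroxy-3-methoxyphenyl)-3-(4-hydroxy-3,5-dimethoxyphenyl)propan-1-ol, with one stereocentre.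
- Forward step: Ag2O (monovalent silver) would oxidise the syringyl phenol of A7 to its para-quinone methide. The ring A phenol would add to the exocyclic carbon in a 5-exo-trig closure, trans to the C3 substituent.
- In favour: it uses the free syringyl phenol of the target as the activating group, so that oxygen needs no protecting group; on this point it is better than the chosen plan. Only one stereocentre has to be made by a reagent-controlled step. Ring A is again bought.
- Against: the ring A phenol is itself oxidisable and competes for the oxidant. The quinone methide has a hydrogen on the adjacent carbon and can tautomerise to a styrene. The trans selectivity is substrate-controlled and may be incomplete. The propanoate chain still has to be built from the bromide in the presence of a free phenol.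
- Comparison: on step count it is equal or slightly better, and on mechanism it is plausible and biomimetic. On structure it forms one C–O bond where the chosen plan builds ring A and the heterocycle together, and its control of C2 is less certain than the aldol of the chosen plan.

Key step: step 10

Remark: benzofuran numbering (O1, C2, C3, C3a, C4 to C7, C7a) is used for the core throughout; metal-bound forms of a product (boron aldolate, lithium acetylide, carboxylate salts) and catalyst-bound organometallic species are described in the text and carry no number.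

## Route

**Step 1**
Reactants: 1 4-bromofuran-2-carbaldehyde; 2 allyloxy(tert-butyl)dimethylsilane
Product: 4 4-[3-(tert-butyldimethylsilyloxy)propyl]furan-2-carbaldehyde, via alkylborane 3 (not isolated)
Conditions: 2 (1.3 equiv), 9-BBN (1.2 equiv), THF, 0 °C to rt; then 1, Pd(dppf)Cl2 (3 mol%), aq. K3PO4, DMF, 50 °C
Reagents that add atoms: none
Why: Anti-Markovnikov hydroboration gives the primary alkylborane 3, which couples with the heteroaryl bromide in a B-alkyl Suzuki–Miyaura reaction; the alkene is in excess so that no B–H is left to reduce the aldehyde, and the non-enolisable aldehyde tolerates the aqueous phosphate base.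

**Step 2**
Reactants: 4; 5 chloroform
Product: 6 (RS)-2,2,2-trichloro-1-{4-[3-(tert-butyldimethylsilyloxy)propyl]furan-2-yl}ethan-1-ol
Conditions: CHCl3 (reagent and solvent), DBU (1.0 equiv), 0 °C to rt
Reagents that add atoms: none
Why: Amidine-promoted addition of the trichloromethyl anion to a non-enolisable aromatic aldehyde; the new carbinol centre is racemic and is destroyed in step 3.

**Step 3**
Reactants: 6
Product: 9 2-{4-[3-(tert-butyldimethylsilyloxy)propyl]furan-2-yl}acetic acid, via dichloroepoxide 7 (not isolated), via acyl chloride 8 (not isolated)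
Conditions: NaBH4 (1.5 equiv), NaOH (3.5 equiv), t-BuOH, 40–55 °C; then aq. citric acid to pH 4, 0 °C
Reagents that add atoms: sodium hydroxide, [Na+].[OH-]
Why: Reductive Jocic–Reeve homologation: the alkoxide closes to the gem-dichloroepoxide 7, hydride opens it at the furfuryl carbon, the dichloroalkoxide collapses to acyl chloride 8 and hydroxide gives the carboxylate; the bulky alcohol solvent and excess hydride disfavour opening by hydroxide to the alpha-hydroxy acid.

**Step 4**
Reactants: 9; 10 (S)-4-benzyl-1,3-oxazolidin-2-one
Product: 12 (S)-4-benzyl-3-(2-{4-[3-(tert-butyldimethylsilyloxy)propyl]furan-2-yl}acetyl)-1,3-oxazolidin-2-one, via mixed anhydride 11 (not isolated)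
Conditions: PivCl (1.1 equiv), Et3N (2.5 equiv), THF, −20 °C; then LiCl (1.2 equiv), 10 (1.05 equiv), −20 °C to rt
Reagents that add atoms: none
Why: N-acylation through the mixed pivalic anhydride, which is attacked at the less hindered carbonyl by the LiCl-activated oxazolidinone; this avoids an acid chloride and an organolithium base on an acid-sensitive furan.

**Step 5**
Reactants: 13 syringaldehyde (4-hydroxy-3,5-dimethoxybenzaldehyde)
Product: 14 4-benzyloxy-3,5-dimethoxybenzaldehyde
Conditions: BnBr (1.1 equiv), K2CO3 (1.5 equiv), DMF, rt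
Reagents that add atoms: benzyl bromide, BrCc1ccccc1
Why: Williamson etherification of the acidic phenol; the benzyl group is stable to base, hydride and organolithium and leaves by hydrogenolysis at the end.

**Step 6**
Reactants: 12; 14
Product: 16 (4S)-4-benzyl-3-[(2R,3S)-3-(4-benzyloxy-3,5-dimethoxyphenyl)-2-{4-[3-(tert-butyldimethylsilyloxy)propyl]furan-2-yl}-3-hydroxypropanoyl]-1,3-oxazolidin-2-one, via boron enolate 15 (not isolated)
Conditions: Bu2BOTf (1.2 equiv), i-Pr2NEt (1.4 equiv), CH2Cl2, −78 to 0 °C; then 14 (1.2 equiv), −78 to 0 °C; pH 7 buffer, MeOH, 30% H2O2, 0 °C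
Reagents that add atoms: none
Why: Evans syn aldol: the (Z)-boron enolate 15 reacts with 14 through a closed Zimmerman–Traxler chair with the aldehyde aryl group equatorial and attack on the enolate face away from the benzyl group of the auxiliary (carbonyl dipoles opposed), which should give the syn (2R,3S) adduct; these centres become C3 and C2 of the target, and syn in the chain corresponds to trans in the ring.

**Step 7**
Reactants: 16
Product: 17 (1S,2R)-1-(4-benzyloxy-3,5-dimethoxyphenyl)-2-{4-[3-(tert-butyldimethylsilyloxy)propyl]furan-2-yl}propane-1,3-diol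
Conditions: LiBH4 (2 equiv), MeOH (2 equiv), THF, 0 °C
Reagents that add atoms: none
Why: Reductive cleavage of the N-acyloxazolidinone to the primary alcohol with return of 10; it is run cold and without delay because the alpha-proton of 16 is doubly activated, and after reduction that centre can no longer epimerise.

**Step 8**
Reactants: 17
Product: 18 (1S,2R)-3-benzyloxy-1-(4-benzyloxy-3,5-dimethoxyphenyl)-2-{4-[3-(tert-butyldimethylsilyloxy)propyl]furan-2-yl}propan-1-ol
Conditions: Ag2O (1.5 equiv), BnBr (1.1 equiv), CH2Cl2, rt, dark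
Reagents that add atoms: benzyl bromide, BrCc1ccccc1
Why: Ag2O-mediated mono-benzylation of a diol, in which the unhindered primary hydroxyl should be alkylated in preference to the hindered secondary benzylic one, without a strong base that would favour double alkylation; no stereocentre is involved.

**Step 9**
Reactants: 18; 19 trichloroethylene
Product: 22 tert-butyl{3-[5-((1S,2R)-3-benzyloxy-1-(4-benzyloxy-3,5-dimethoxyphenyl)-1-ethynyloxypropan-2-yl)furan-3-yl]propoxy}dimethylsilane, via dichlorovinyl ether 20 (not isolated), via chloroalkynyl ether 21 (not isolated)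
Conditions: KH (30% in mineral oil, 2.2 equiv), THF, 0 °C to rt; 19 (1.1 equiv), −50 °C to rt; n-BuLi (2.4 equiv), −78 to −50 °C; MeOH, −78 °C; cold pH 7 work-up, filtration through Et3N-deactivated silica below 20 °C, used at once
Reagents that add atoms: none
Why: Alkynyl ether synthesis from trichloroethylene: KH turns 19 into dichloroacetylene, which exists only in cold solution under argon and is consumed as it forms; the potassium alkoxide of 18 adds to it to give the (E)-dichlorovinyl ether 20, n-BuLi eliminates HCl to 21 and exchanges chlorine for lithium, and methanol protonates the acetylide. The carbinol C–O bond is never broken, so C2 keeps its configuration, and the silyl and benzyl ethers should tolerate the short low-temperature exposure to n-BuLi.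

**Step 10**
Reactants: 22
Product: 25 (2S,3R)-3-(benzyloxymethyl)-2-(4-benzyloxy-3,5-dimethoxyphenyl)-5-[3-(tert-butyldimethylsilyloxy)propyl]-2,3-dihydrobenzofuran-7-ol, via oxepine 23 (not isolated), via arene oxide 24 (not isolated)
Conditions: (Ph3P)AuNTf2 (5 mol%), 2,6-di-tert-butylpyridine (10 mol%), 4 Å molecular sieves, CH2Cl2 (0.02 M), 0 °C to rt
Reagents that add atoms: none
Why: Proposed new method: cationic monovalent gold should activate the terminal alkynyl ether of 22 as a gold keteniumyl species that is electrophilic at the oxygen-bearing carbon, and the tether-bearing furan alpha-carbon attacks it in a 5-exo-dig ipso fashion, closing the dihydrofuran ring (O1, C2, C3, C3a, C7a) and giving a cyclopropyl gold carbene that cannot rearomatise by proton loss. Cleavage of the furan C–O bond then gives a (Z)-dienal gold carbene, the aldehyde oxygen adds to the carbene carbon with release of gold to give oxepine 23, and disrotatory 6π electrocyclisation to arene oxide 24 closes ring A by forming C6–C7. Opening of 24 places the cation on the pentadienyl system that ends at C7a, where the lone pair of O1 stabilises it, so the oxygen stays on C7 and tautomerisation gives the 7-phenol; the other opening would put the charge beta to O1. The closest known reaction type is the gold-catalysed furan–yne phenol synthesis of furans carrying a terminal alkyne on a three-atom carbon-, nitrogen- or oxygen-linked tether, which has the same tether length and the same ortho-phenol outcome, and the alkynyl ether as alkyne component is the new element. No stereocentre is formed, and C2 and C3 are untouched because neither is ionised or enolised under neutral, buffered conditions. The step needs attack at the oxygen-bearing alkyne carbon (secured by the polarisation of the alkynyl ether), the furan as nucleophile and not the syringyl ring or the benzyl ether oxygen (secured by its higher nucleophilicity and the five-membered closure), and cyclisation faster than hydration or loss of ketene (secured by molecular sieves, the hindered pyridine, dilution and low temperature).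

**Step 11**
Reactants: 25
Product: 26 tert-butyl{3-[(2S,3R)-3-(benzyloxymethyl)-2-(4-benzyloxy-3,5-dimethoxyphenyl)-7-methoxy-2,3-dihydrobenzofuran-5-yl]propoxy}dimethylsilane
Conditions: MeI (1.5 equiv), K2CO3 (2 equiv), acetone, 50 °C
Reagents that add atoms: iodomethane, CI
Why: Williamson methylation of the only free hydroxyl, a phenol, with a weak base; silyl and benzyl ethers are inert.

**Step 12**
Reactants: 26
Product: 27 3-[(2S,3R)-3-(benzyloxymethyl)-2-(4-benzyloxy-3,5-dimethoxyphenyl)-7-methoxy-2,3-dihydrobenzofuran-5-yl]propan-1-ol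
Conditions: TBAF (1.2 equiv), THF, 0 °C to rt
Reagents that add atoms: none
Why: Fluoride-induced cleavage of the primary silyl ether, driven by Si–F bond formation; the benzyl and methyl ethers and both stereocentres are unaffected.

**Step 13**
Reactants: 27
Product: 29 3-[(2S,3R)-3-(benzyloxymethyl)-2-(4-benzyloxy-3,5-dimethoxyphenyl)-7-methoxy-2,3-dihydrobenzofuran-5-yl]propanoic acid, via aldehyde 28 (not isolated)
Conditions: TEMPO (0.2 equiv), PhI(OAc)2 (2.5 equiv), MeCN/H2O 1:1, rt
Reagents that add atoms: water, O
Why: Oxoammonium-catalysed oxidation of the primary alcohol to aldehyde 28, whose hydrate is oxidised on to the acid in the aqueous medium; no free phenol is present and aryl ethers tolerate this mild oxidant.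

**Step 14**
Reactants: 29
Product: 30 methyl 3-[(2S,3R)-3-(benzyloxymethyl)-2-(4-benzyloxy-3,5-dimethoxyphenyl)-7-methoxy-2,3-dihydrobenzofuran-5-yl]propanoate
Conditions: MeI (1.5 equiv), K2CO3 (1.5 equiv), DMF, rt
Reagents that add atoms: iodomethane, CI
Why: SN2 O-alkylation of the carboxylate gives the methyl ester without acid, so the benzylic C2–O1 bond is never exposed to ionising conditions.

**Step 15**
Reactants: 30
Product: 31 methyl 3-[(2S,3R)-2-(4-hydroxy-3,5-dimethoxyphenyl)-3-(hydroxymethyl)-7-methoxy-2,3-dihydrobenzofuran-5-yl]propanoate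
Conditions: H2 (1 atm), Pd/C (10 wt%), EtOAc/MeOH, rt
Reagents that add atoms: none
Why: Hydrogenolysis of the two exocyclic benzyl ethers; the endocyclic benzylic C2–O1 bond is cleaved much more slowly under neutral conditions, and the reaction is stopped after uptake of two equivalents of hydrogen.

## Compound list

1 | 4-bromofuran-2-carbaldehyde | O=Cc1cc(Br)co1 | starting material
2 | allyloxy(tert-butyl)dimethylsilane | C=CCO[Si](C)(C)C(C)(C)C | starting material
3 | 9-[3-(tert-butyldimethylsilyloxy)propyl]-9-borabicyclo[3.3.1]nonane | CC(C)(C)[Si](C)(C)OCCCB1C2CCCC1CCC2 | intermediate (not isolated)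
4 | 4-[3-(tert-butyldimethylsilyloxy)propyl]furan-2-carbaldehyde | CC(C)(C)[Si](C)(C)OCCCc1coc(C=O)c1 | intermediate
5 | chloroform | ClC(Cl)Cl | starting material
6 | (RS)-2,2,2-trichloro-1-{4-[3-(tert-butyldimethylsilyloxy)propyl]furan-2-yl}ethan-1-ol (racemic) | CC(C)(C)[Si](C)(C)OCCCc1coc(c1)C(O)C(Cl)(Cl)Cl | intermediate
7 | tert-butyl{3-[5-(3,3-dichlorooxiran-2-yl)furan-3-yl]propoxy}dimethylsilane (racemic) | CC(C)(C)[Si](C)(C)OCCCc1coc(c1)C1OC1(Cl)Cl | intermediate (not isolated)
8 | 2-{4-[3-(tert-butyldimethylsilyloxy)propyl]furan-2-yl}acetyl chloride | CC(C)(C)[Si](C)(C)OCCCc1coc(CC(Cl)=O)c1 | intermediate (not isolated)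
9 | 2-{4-[3-(tert-butyldimethylsilyloxy)propyl]furan-2-yl}acetic acid | CC(C)(C)[Si](C)(C)OCCCc1coc(CC(O)=O)c1 | intermediate
10 | (S)-4-benzyl-1,3-oxazolidin-2-one | O=C1N[C@@H](Cc2ccccc2)CO1 | starting material
11 | 2-{4-[3-(tert-butyldimethylsilyloxy)propyl]furan-2-yl}acetic pivalic anhydride | CC(C)(C)[Si](C)(C)OCCCc1coc(CC(=O)OC(=O)C(C)(C)C)c1 | intermediate (not isolated)
12 | (S)-4-benzyl-3-(2-{4-[3-(tert-butyldimethylsilyloxy)propyl]furan-2-yl}acetyl)-1,3-oxazolidin-2-one | CC(C)(C)[Si](C)(C)OCCCc1coc(CC(=O)N2C(=O)OC[C@@H]2Cc2ccccc2)c1 | intermediate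
13 | syringaldehyde (4-hydroxy-3,5-dimethoxybenzaldehyde) | COc1cc(C=O)cc(OC)c1O | starting material
14 | 4-benzyloxy-3,5-dimethoxybenzaldehyde | COc1cc(C=O)cc(OC)c1OCc1ccccc1 | intermediate
15 | dibutylboron (Z)-enolate of 12 (O–B and furyl cis) | CC(C)(C)[Si](C)(C)OCCCc1coc(c1)/C=C(\OB(CCCC)CCCC)N1C(=O)OC[C@@H]1Cc1ccccc1 | intermediate (not isolated)
16 | (4S)-4-benzyl-3-[(2R,3S)-3-(4-benzyloxy-3,5-dimethoxyphenyl)-2-{4-[3-(tert-butyldimethylsilyloxy)propyl]furan-2-yl}-3-hydroxypropanoyl]-1,3-oxazolidin-2-one | CC(C)(C)[Si](C)(C)OCCCc1coc(c1)[C@H](C(=O)N1C(=O)OC[C@@H]1Cc1ccccc1)[C@@H](c1cc(OC)c(OCc2ccccc2)c(OC)c1)O | intermediate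
17 | (1S,2R)-1-(4-benzyloxy-3,5-dimethoxyphenyl)-2-{4-[3-(tert-butyldimethylsilyloxy)propyl]furan-2-yl}propane-1,3-diol | CC(C)(C)[Si](C)(C)OCCCc1coc(c1)[C@H](CO)[C@@H](c1cc(OC)c(OCc2ccccc2)c(OC)c1)O | intermediate
18 | (1S,2R)-3-benzyloxy-1-(4-benzyloxy-3,5-dimethoxyphenyl)-2-{4-[3-(tert-butyldimethylsilyloxy)propyl]furan-2-yl}propan-1-ol | CC(C)(C)[Si](C)(C)OCCCc1coc(c1)[C@H](COCc1ccccc1)[C@@H](c1cc(OC)c(OCc2ccccc2)c(OC)c1)O | intermediate
19 | trichloroethylene | ClC=C(Cl)Cl | starting material
20 | tert-butyl{3-[5-((1S,2R)-3-benzyloxy-1-(4-benzyloxy-3,5-dimethoxyphenyl)-1-[(E)-1,2-dichlorovinyloxy]propan-2-yl)furan-3-yl]propoxy}dimethylsilane | CC(C)(C)[Si](C)(C)OCCCc1coc(c1)[C@H](COCc1ccccc1)[C@@H](c1cc(OC)c(OCc2ccccc2)c(OC)c1)O/C(Cl)=C\Cl | intermediate (not isolated)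
21 | tert-butyl{3-[5-((1S,2R)-3-benzyloxy-1-(4-benzyloxy-3,5-dimethoxyphenyl)-1-(chloroethynyloxy)propan-2-yl)furan-3-yl]propoxy}dimethylsilane | CC(C)(C)[Si](C)(C)OCCCc1coc(c1)[C@H](COCc1ccccc1)[C@@H](c1cc(OC)c(OCc2ccccc2)c(OC)c1)OC#CCl | intermediate (not isolated)
22 | tert-butyl{3-[5-((1S,2R)-3-benzyloxy-1-(4-benzyloxy-3,5-dimethoxyphenyl)-1-ethynyloxypropan-2-yl)furan-3-yl]propoxy}dimethylsilane | CC(C)(C)[Si](C)(C)OCCCc1coc(c1)[C@H](COCc1ccccc1)[C@@H](c1cc(OC)c(OCc2ccccc2)c(OC)c1)OC#C | intermediate
23 | oxepine valence isomer of 24: (2S,3R)-2,3-dihydrofuran ring fused to an oxepine whose oxygen lies between C6 and C7, with C=C at C3a=C4, C5=C6 and C7=C7a; substituents as in 25 | CC(C)(C)[Si](C)(C)OCCCC1=COC=C2O[C@H](c3cc(OC)c(OCc4ccccc4)c(OC)c3)[C@@H](COCc3ccccc3)C2=C1 | intermediate (not isolated)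
24 | 6,7-epoxide (arene oxide) of the (2S,3R)-2,3,6,7-tetrahydrobenzofuran, with C=C at C3a=C7a and C4=C5; substituents as in 25; epoxide face not defined | CC(C)(C)[Si](C)(C)OCCCC1=CC2=C(C3OC13)O[C@H](c1cc(OC)c(OCc3ccccc3)c(OC)c1)[C@H]2COCc1ccccc1 | intermediate (not isolated)
25 | (2S,3R)-3-(benzyloxymethyl)-2-(4-benzyloxy-3,5-dimethoxyphenyl)-5-[3-(tert-butyldimethylsilyloxy)propyl]-2,3-dihydrobenzofuran-7-ol | CC(C)(C)[Si](C)(C)OCCCc1cc(O)c2c(c1)[C@H](COCc1ccccc1)[C@@H](c1cc(OC)c(OCc3ccccc3)c(OC)c1)O2 | intermediate
26 | tert-butyl{3-[(2S,3R)-3-(benzyloxymethyl)-2-(4-benzyloxy-3,5-dimethoxyphenyl)-7-methoxy-2,3-dihydrobenzofuran-5-yl]propoxy}dimethylsilane | CC(C)(C)[Si](C)(C)OCCCc1cc(OC)c2c(c1)[C@H](COCc1ccccc1)[C@@H](c1cc(OC)c(OCc3ccccc3)c(OC)c1)O2 | intermediate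
27 | 3-[(2S,3R)-3-(benzyloxymethyl)-2-(4-benzyloxy-3,5-dimethoxyphenyl)-7-methoxy-2,3-dihydrobenzofuran-5-yl]propan-1-ol | OCCCc1cc(OC)c2c(c1)[C@H](COCc1ccccc1)[C@@H](c1cc(OC)c(OCc3ccccc3)c(OC)c1)O2 | intermediate
28 | 3-[(2S,3R)-3-(benzyloxymethyl)-2-(4-benzyloxy-3,5-dimethoxyphenyl)-7-methoxy-2,3-dihydrobenzofuran-5-yl]propanal | O=CCCc1cc(OC)c2c(c1)[C@H](COCc1ccccc1)[C@@H](c1cc(OC)c(OCc3ccccc3)c(OC)c1)O2 | intermediate (not isolated)
29 | 3-[(2S,3R)-3-(benzyloxymethyl)-2-(4-benzyloxy-3,5-dimethoxyphenyl)-7-methoxy-2,3-dihydrobenzofuran-5-yl]propanoic acid | OC(=O)CCc1cc(OC)c2c(c1)[C@H](COCc1ccccc1)[C@@H](c1cc(OC)c(OCc3ccccc3)c(OC)c1)O2 | intermediate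
30 | methyl 3-[(2S,3R)-3-(benzyloxymethyl)-2-(4-benzyloxy-3,5-dimethoxyphenyl)-7-methoxy-2,3-dihydrobenzofuran-5-yl]propanoate | COC(=O)CCc1cc(OC)c2c(c1)[C@H](COCc1ccccc1)[C@@H](c1cc(OC)c(OCc3ccccc3)c(OC)c1)O2 | intermediate
31 | methyl 3-[(2S,3R)-2-(4-hydroxy-3,5-dimethoxyphenyl)-3-(hydroxymethyl)-7-methoxy-2,3-dihydrobenzofuran-5-yl]propanoate | COC(=O)CCc1cc(OC)c2c(c1)[C@H](CO)[C@@H](c1cc(OC)c(O)c(OC)c1)O2 | target

## Step count and least certain steps

Total: 15 steps. Longest linear sequence: 14 steps (steps 1 to 4 and 6 to 15, from 1); step 5 is a one-step side branch.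

**Step 10 (key step).** The alkynyl ether may be lost before it cyclises: by hydration to the acetate with adventitious water, by ionisation of the benzylic C–O bond or retro-ene loss of ketene under the Lewis-acidic catalyst, or by capture of the activated alkyne by the syringyl ring in place of the furan. The fallback uses known chemistry only, sets out from 14 and 10 and returns to the route at 31; ring A is bought as an arene.
- Commercial 5-bromo-2-hydroxy-3-methoxybenzaldehyde F1 is protected (4-methoxybenzyl chloride, K2CO3, DMF) as 5-bromo-3-methoxy-2-(4-methoxybenzyloxy)benzaldehyde F2.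
- F2 is homologated as in steps 2 and 3 through the trichloromethyl carbinol F3 to the arylacetic acid F4, which is acylated onto 10 as in step 4 to give the imide F5.
- The syn aldol reaction of F5 with 14 under the conditions of step 6 should give the adduct F6, and LiBH4 reduction the diol F7.
- Trifluoroacetic acid with anisole in CH2Cl2 at 0 °C removes the 4-methoxybenzyl group and ionises the benzylic alcohol. The freed phenol closes the O1–C2 bond to the trans-dihydrobenzofuran bromide F8; C3 is untouched and C2 settles trans to it. A short K2CO3/MeOH treatment would cleave any trifluoroacetate.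
- A Heck reaction of F8 with methyl acrylate (Pd(OAc)2, P(o-tol)3, Et3N, DMF, 90 °C) gives the cinnamate F9. Hydrogenation over Pd/C as in step 15 saturates the alkene and removes the benzyl ether to give 31.

**Step 9.** The hindered secondary alkoxide may capture the transient dichloroacetylene incompletely, and the benzylic alkynyl ether may decompose thermally (sigmatropic or retro-ene) during isolation. The fallback sets out from 18 and returns at 22; it brings in the two carbons without strong base. Formylation (acetic formic anhydride, pyridine, 0 °C) gives the formate F10. Dibromo-olefination of the formate carbonyl (CBr4, PPh3, CH2Cl2, 0 °C) gives the 2,2-dibromovinyl ether F11. n-BuLi (2.1 equiv, THF, −78 °C; elimination of HBr, then bromine–lithium exchange) and a methanol quench give 22.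

**Step 3.** The chloroform addition may reverse under the alkaline conditions, with reduction of the freed aldehyde, and the silyl ether may be partly lost in warm alkali. The fallback sets out from 4 and returns at 9. Wittig methylenation (methyltriphenylphosphonium bromide, KOt-Bu, THF, 0 °C) gives the vinylfuran F12. Hydroboration with 9-BBN and oxidation (NaOH, H2O2, 0 °C) give the primary alcohol F13. Oxidation with TEMPO and PhI(OAc)2 in aqueous MeCN gives 9.

**Step 8.** Site selectivity may be poor, with benzylation of the secondary hydroxyl or of both. The fallback sets out from 16 and returns at 18; it removes the need for selectivity.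
- The carbinol is silylated (TESOTf, 2,6-lutidine, CH2Cl2, −78 °C) to the triethylsilyl ether F14.
- LiBH4 reduction gives the primary alcohol F15.
- Neutral benzylation (2-benzyloxy-1-methylpyridinium triflate, MgO, trifluorotoluene, 85 °C, chosen to avoid base-induced silyl migration) gives the benzyl ether F16.
- Selective removal of the triethylsilyl group (PPTS, MeOH, 0 °C) leaves the primary tert-butyldimethylsilyl ether and gives 18.

**Step 15.** Over-reduction may open the benzylic C2–O1 bond, or the alkyl benzyl ether may cleave slowly. The fallback sets out from 30 and returns at 31: Lewis-acid debenzylation with BCl3 and pentamethylbenzene as cation scavenger in CH2Cl2 at −78 °C, which involves no hydrogen and makes no new compound.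

## Further compounds

F1 | step 10 | 5-bromo-2-hydroxy-3-methoxybenzaldehyde | O=Cc1cc(Br)cc(OC)c1O
F2 | step 10 | 5-bromo-3-methoxy-2-(4-methoxybenzyloxy)benzaldehyde | O=Cc1cc(Br)cc(OC)c1OCc1ccc(OC)cc1
F3 | step 10 | (RS)-1-[5-bromo-3-methoxy-2-(4-methoxybenzyloxy)phenyl]-2,2,2-trichloroethan-1-ol (racemic) | OC(c1cc(Br)cc(OC)c1OCc1ccc(OC)cc1)C(Cl)(Cl)Cl
F4 | step 10 | 2-[5-bromo-3-methoxy-2-(4-methoxybenzyloxy)phenyl]acetic acid | OC(=O)Cc1cc(Br)cc(OC)c1OCc1ccc(OC)cc1
F5 | step 10 | (S)-4-benzyl-3-{2-[5-bromo-3-methoxy-2-(4-methoxybenzyloxy)phenyl]acetyl}-1,3-oxazolidin-2-one | O=C(Cc1cc(Br)cc(OC)c1OCc1ccc(OC)cc1)N1C(=O)OC[C@@H]1Cc1ccccc1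
F6 | step 10 | (4S)-4-benzyl-3-[(2S,3S)-3-(4-benzyloxy-3,5-dimethoxyphenyl)-2-[5-bromo-3-methoxy-2-(4-methoxybenzyloxy)phenyl]-3-hydroxypropanoyl]-1,3-oxazolidin-2-one | COc1cc(Br)cc(c1OCc1ccc(OC)cc1)[C@H](C(=O)N1C(=O)OC[C@@H]1Cc1ccccc1)[C@@H](c1cc(OC)c(OCc2ccccc2)c(OC)c1)O
F7 | step 10 | (1S,2R)-1-(4-benzyloxy-3,5-dimethoxyphenyl)-2-[5-bromo-3-methoxy-2-(4-methoxybenzyloxy)phenyl]propane-1,3-diol | COc1cc(Br)cc(c1OCc1ccc(OC)cc1)[C@H](CO)[C@@H](c1cc(OC)c(OCc2ccccc2)c(OC)c1)O
F8 | step 10 | [(2S,3R)-2-(4-benzyloxy-3,5-dimethoxyphenyl)-5-bromo-7-methoxy-2,3-dihydrobenzofuran-3-yl]methanol | Brc1cc(OC)c2c(c1)[C@H](CO)[C@@H](c1cc(OC)c(OCc3ccccc3)c(OC)c1)O2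
F9 | step 10 | methyl (E)-3-[(2S,3R)-2-(4-benzyloxy-3,5-dimethoxyphenyl)-3-(hydroxymethyl)-7-methoxy-2,3-dihydrobenzofuran-5-yl]acrylate | COC(=O)/C=C/c1cc(OC)c2c(c1)[C@H](CO)[C@@H](c1cc(OC)c(OCc3ccccc3)c(OC)c1)O2
F10 | step 9 | (1S,2R)-3-benzyloxy-1-(4-benzyloxy-3,5-dimethoxyphenyl)-2-{4-[3-(tert-butyldimethylsilyloxy)propyl]furan-2-yl}propyl formate | CC(C)(C)[Si](C)(C)OCCCc1coc(c1)[C@H](COCc1ccccc1)[C@@H](c1cc(OC)c(OCc2ccccc2)c(OC)c1)OC=O
F11 | step 9 | tert-butyl{3-[5-((1S,2R)-3-benzyloxy-1-(4-benzyloxy-3,5-dimethoxyphenyl)-1-(2,2-dibromovinyloxy)propan-2-yl)furan-3-yl]propoxy}dimethylsilane | CC(C)(C)[Si](C)(C)OCCCc1coc(c1)[C@H](COCc1ccccc1)[C@@H](c1cc(OC)c(OCc2ccccc2)c(OC)c1)OC=C(Br)Br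
F12 | step 3 | tert-butyldimethyl[3-(5-vinylfuran-3-yl)propoxy]silane | CC(C)(C)[Si](C)(C)OCCCc1coc(C=C)c1
F13 | step 3 | 2-{4-[3-(tert-butyldimethylsilyloxy)propyl]furan-2-yl}ethan-1-ol | CC(C)(C)[Si](C)(C)OCCCc1coc(CCO)c1
F14 | step 8 | (4S)-4-benzyl-3-[(2R,3S)-3-(4-benzyloxy-3,5-dimethoxyphenyl)-2-{4-[3-(tert-butyldimethylsilyloxy)propyl]furan-2-yl}-3-(triethylsilyloxy)propanoyl]-1,3-oxazolidin-2-one | CC(C)(C)[Si](C)(C)OCCCc1coc(c1)[C@H](C(=O)N1C(=O)OC[C@@H]1Cc1ccccc1)[C@@H](c1cc(OC)c(OCc2ccccc2)c(OC)c1)O[Si](CC)(CC)CC
F15 | step 8 | (2R,3S)-3-(4-benzyloxy-3,5-dimethoxyphenyl)-2-{4-[3-(tert-butyldimethylsilyloxy)propyl]furan-2-yl}-3-(triethylsilyloxy)propan-1-ol | CC(C)(C)[Si](C)(C)OCCCc1coc(c1)[C@H](CO)[C@@H](c1cc(OC)c(OCc2ccccc2)c(OC)c1)O[Si](CC)(CC)CC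
F16 | step 8 | tert-butyl{3-[5-((1S,2R)-3-benzyloxy-1-(4-benzyloxy-3,5-dimethoxyphenyl)-1-(triethylsilyloxy)propan-2-yl)furan-3-yl]propoxy}dimethylsilane | CC(C)(C)[Si](C)(C)OCCCc1coc(c1)[C@H](COCc1ccccc1)[C@@H](c1cc(OC)c(OCc2ccccc2)c(OC)c1)O[Si](CC)(CC)CC
F0 | step 15 | none | none
A1 | alternative 1 | methyl (2S,3S)-5-bromo-2-(3,5-dimethoxy-4-pivaloyloxyphenyl)-7-methoxy-2,3-dihydrobenzofuran-3-carboxylate | Brc1cc(OC)c2c(c1)[C@H](C(=O)OC)[C@@H](c1cc(OC)c(OC(=O)C(C)(C)C)c(OC)c1)O2
A2 | alternative 1 | (2S)-6-bromo-2-(3,5-dimethoxy-4-pivaloyloxyphenyl)-8-methoxychroman-4-one | Brc1cc(OC)c2c(c1)C(=O)C[C@@H](c1cc(OC)c(OC(=O)C(C)(C)C)c(OC)c1)O2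
A3 | alternative 2 | methyl 3-[(2S,3R)-2-(4-benzyloxy-3,5-dimethoxyphenyl)-3-(tert-butyldimethylsilyloxymethyl)-7-methoxy-2,3-dihydrobenzofuran-5-yl]propanoate | COC(=O)CCc1cc(OC)c2c(c1)[C@H](CO[Si](C)(C)C(C)(C)C)[C@@H](c1cc(OC)c(OCc3ccccc3)c(OC)c1)O2
A4 | alternative 2 | methyl 3-{4-hydroxy-3-methoxy-5-[2-(tert-butyldimethylsilyloxy)-1-(4-methylphenylsulfonyl)ethyl]phenyl}propanoate (racemic) | COC(=O)CCc1cc(OC)c(O)c(c1)C(CO[Si](C)(C)C(C)(C)C)S(=O)(=O)c1ccc(C)cc1
A5 | alternative 2 | 1-(4-benzyloxy-3,5-dimethoxybenzyl)-trans-2,5-dimethylthiolan-1-ium triflate (one enantiomer, of the required handedness; the SMILES omits its configuration) | CC1CCC(C)[S+]1Cc1cc(OC)c(OCc2ccccc2)c(OC)c1.[O-]S(=O)(=O)C(F)(F)F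
A6 | alternative 3 | 4-[(2S,3R)-5-bromo-3-(hydroxymethyl)-7-methoxy-2,3-dihydrobenzofuran-2-yl]-2,6-dimethoxyphenol | Brc1cc(OC)c2c(c1)[C@H](CO)[C@@H](c1cc(OC)c(O)c(OC)c1)O2
A7 | alternative 3 | (2R)-2-(5-bromo-2-hydroxy-3-methoxyphenyl)-3-(4-hydroxy-3,5-dimethoxyphenyl)propan-1-ol | Brc1cc(OC)c(O)c(c1)[C@H](CO)Cc1cc(OC)c(O)c(OC)c1
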